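(The rate constants belong to no real substance.)

The constants gave me one number to carry through this flask.

    substrate + catalyst intermediate A → catalyst intermediate B (k1 = 3.1 M⁻¹ s⁻¹)
    catalyst intermediate B → by-product + catalyst intermediate C (k2 = 0.42 s⁻¹)
    catalyst intermediate C → free catalyst + product (k3 = 0.60 s⁻¹)
    catalyst intermediate B → spent catalyst (k4 = 0.0019 s⁻¹)
    reagent + free catalyst ⇌ catalyst intermediate A (K5 = 9.0 M⁻¹, k5 = 0.77 M⁻¹ s⁻¹)

substrate 0.20 M; reagent 0.120 M; free catalyst 1.0 mM

- the form that holds most of the catalyst when 30% of the substrate are converted (catalyst intermediate B / catalyst intermediate A / free catalyst / catalyst intermediate C / spent catalyst)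
- its share of the catalyst then
- apparent order in reagent when 30% of the substrate are converted (percent change of the rate of making product for one percent more reagent charged)
- factor on the rate of making product when 30% of the substrate are converted if free catalyst is charged twice over

Catalyst intermediate B goes forward with 0.42 s⁻¹ and turns into spent catalyst with 0.0019 s⁻¹, so I reckoned

loss = 0.0019 s⁻¹ / (0.42 s⁻¹ + 0.0019 s⁻¹) = 0.450%,

the loss per turnover: the fraction of passages through catalyst intermediate B that end in spent catalyst.

Each round uses one reagent and one substrate. The reagent is the limiting reagent, charged at 0.120 M, less than the 0.20 M of substrate. My product curve therefore had to level off at 60.0% of the substrate. Spent catalyst would then stand at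

loss × 0.120 M = 0.540 mM,

less than the 1.0 mM charged, so I took the ceiling to be the reagent's.

For the starting slope I added the time a working catalyst spends in each form per round, with the reverse of the reagent binding step at 0.0856 s⁻¹. At the charge, the round time came to 18.0 s, which gives a slope of 0.200 M h⁻¹.

The curve bends by 30% conversion. There the reagent balance leaves

0.120 M − 0.0600 M = 0.0600 M

of reagent, half its charge, leaving aside the reagent held in catalyst intermediate A, and the loss gives 0.270 mM of spent catalyst. The round time had grown to 32.3 s, so the slope fell to 0.0814 M h⁻¹. Free catalyst, the resting state, came to 58.6% of the catalyst by my reckoning. Taking spent catalyst as the same 0.270 mM at this conversion and the round time as unchanged, I got a factor of 2.37 for twice the catalyst charged.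

The forecast named free catalyst at 58.7%, with an order of 1.61 in reagent, and gave a factor of 2.37 on the ground that “Doubling catalyst leaves spent at 0.27 mM”.

The simulation gave free catalyst at 58.7%, an order of 1.6 and a factor of 2.37, with 27.0% of the catalyst spent at 0.463 h. At 0.300 h, catalyst intermediate B went to by-product and catalyst intermediate C 220 times as fast as to spent catalyst. Carried to the whole reagent charge, the loss per turnover gives 54.0% of the catalyst spent, and at 10.0 h the flask stood with reagent at 0%, product at 59.7% and spent catalyst at 54.0%.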